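One chain, living or dead, counts once, so the average length is monomer in chains divided by the chain count c(chains), the chains begun.

| setting | alder | cedar | oak | south-east | south-west |
|---|---|---|---|---|---|
| free monomer | 0.20 M | 0.20 M | 0.20 M | 0.20 M | 0.20 M |
| transfer agent | 2.1 mM | 2.7 mM | 3.5 mM | 2.00 mM | 4.00 mM |
| initiator | 6.9 mol% | 6.9 mol% | 6.9 mol% | 6.9 mol% | 6.9 mol% |
| remark | run made earlier | run made earlier | run made earlier |  |  |
| time |  |  |  | 40 h | 40 h |

- alder (time / h: monomer in chains / %): 2.00: 6.5; 5.00: 13.8; 10.0: 25.6; 15.0: 33.7; 20.0: 41.1
- cedar (time / h: monomer in chains / %): 1.50: 4.8; 3.00: 9.4; 6.00: 16.1; 10.0: 23.3; 20.0: 37.8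
- oak (time / h: monomer in chains / %): 2.00: 6.2; 5.00: 14.3; 10.0: 22.2; 15.0: 28.8; 20.0: 35.2

(readings scatter by 0.5 percentage points)

- the average divides the monomer in chains by the number of chains begun, living and dead together
- the earlier runs do not show the number of chains; that part of a forecast is a guess

- which of the two ends with the longer chains by the average number of monomer units in a chain (chains begun, living or dead) ("neither" if they lie within 10%) (south-east / south-west / neither)
- average number of monomer units in a chain (chains begun, living or dead) at the end, south-east
- average number of monomer units in a chain (chains begun, living or dead) at the end, south-west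

1. You read the pseudo-first-order slope of free monomer, ln(1/(1−x))/t. It starts at 0.0336 h⁻¹ in alder and 0.0320 h⁻¹ in oak, alike although oak holds more transfer agent. So I take it that the agent begins no chains, and that one count serves these runs and both new flasks. The mean start slope, with cedar, is 0.0328 h⁻¹.

2. Between 10.0 h and 20.0 h the slope is 0.0234 h⁻¹ in alder and lower in oak, 0.0183 h⁻¹. Suppose the slope follows the living ends and each transfer agent stops one. Once the agent has reacted, the late slope over the start slope is then 1 − c(transfer agent)/c(chains).

3. This gives two ways to one number. Alder gives 7.30 mM and oak 7.91 mM, so they part. The rule assumes the agent has finished reacting, and the larger charge is likely further from that, so oak cheats more. Joining the two in a straight line to zero charge, I commit to the chain count c(chains) = 6.38 mM.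

4. Continuing from alder's last reading at the end slope gives south-east 62.5% monomer in chains. Continuing from oak's gives south-west 49.3%. My lengths are 19.6 and 15.4.

5. The forecast differs from my reckoning. It says south-east, with 24 (8 to 55) and 13 (5.5 to 24), on the ground “I assume every agent molecule starts a chain”.

The simulation gives south-east, with 24.7 and 18.4.

    free monomer + initiator → living end + monomer in chains (k = 3.50 M⁻¹ h⁻¹)
    free monomer + living end → monomer in chains + living end, rate k2*[living end]*[free monomer] (k = 7.00 M⁻¹ h⁻¹)
    living end + transfer agent → dead chain (kL = 29.0 M⁻¹ h⁻¹)
    2 initiator → spent initiator (k = 120 M⁻¹ h⁻¹)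

South-east has not come to rest at 40.0 h: free monomer goes from 37.6% to 0.0173% by 400 h, and the length from 24.7 to 39.6. Living ends plus dead chains in south-east hold 5.05 mM, then 5.05 mM, less than my c(chains) of 6.38 mM. Free monomer charged over my count gives 31.3, below the simulated 39.6. Left ten times as long, south-west reaches a length of 38.2, up from 18.4. A neighbouring flask like south-west, with 1.60 mM transfer agent, reaches 65.3% monomer in chains. My count makes that a length of 20.5, and the flask gives 25.9 on 5.05 mM of chains begun.

The numbers in the tables come from a simulation with made-up constants; noise was put on by code.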